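**Retrosynthetic overview**

- Melanocin E (21) comes from its 6,7-dibenzyl ether 20 by hydrogenolysis. Ring A (C4a, C5–C8, C8a) and the anisyl ring are bought as aldehydes, so ring B (C1–C4, C4a, C8a) is the only ring to build.
- The route rests on this feature of ring B: C1 carries the anisyl ring, C2 and C3 carry the two formamides, and C4a/C8a are the fusion carbons. Cutting the single bond C1–C8a therefore opens ring B to the 1,4-diaryl-2,3-diformamidobuta-1,3-diene 18, in which the future C8a is an arene carbon bearing a disposable OMe group.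
- 18 comes from the bis(arylidene)succinic acid 14 by a double Curtius rearrangement, with both isocyanates converted to formamides by formic acid.
- 14 comes from diethyl succinate by two successive Stobbe condensations, first with 4-methoxybenzaldehyde and then with aldehyde 6. Aldehyde 6 comes from 3,4-bis(benzyloxy)benzaldehyde by Baeyer–Villiger (Dakin-type) oxidation, O-methylation and Vilsmeier formylation.
- Ring order: ring A and the anisyl ring are present from the start; ring B is closed in step 8, and step 9 only removes the benzyl groups.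

Key step: step 8

Remark on the chemistry: both Stobbe condensations are assumed to give mainly the E-arylidene geometry (aryl trans to the carboxyl group on the same alkene). Minor geometric isomers need not be removed, because the light used in step 8 interconverts the alkene geometries. Compounds 13–18 are light-sensitive and should be handled under subdued light.

**Route**

Step 1
Reactants: 1 3,4-bis(benzyloxy)benzaldehyde
Product: 3 3,4-bis(benzyloxy)phenol, via aryl formate 2 (not isolated)
Conditions: mCPBA, CH2Cl2, 0 °C to rt; then K2CO3 (cat.), MeOH, rt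
Reagents that add atoms: mCPBA (3-chloroperoxybenzoic acid), O=C(OO)c1cccc(Cl)c1
Why: Baeyer–Villiger (Dakin-type) oxidation, in which the electron-rich aryl group migrates in the Criegee adduct to give formate 2, and mild methanolysis then frees the phenol without touching the benzyl ethers.

Step 2
Reactants: 3 3,4-bis(benzyloxy)phenol
Product: 4 1,2-bis(benzyloxy)-4-methoxybenzene
Conditions: MeI, K2CO3, acetone, reflux
Reagents that add atoms: iodomethane, CI
Why: Williamson ether synthesis, an SN2 methylation of the phenoxide with no competing nucleophile in the molecule.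

Step 3
Reactants: 4 1,2-bis(benzyloxy)-4-methoxybenzene
Product: 6 4,5-bis(benzyloxy)-2-methoxybenzaldehyde, via iminium chloride 5 (not isolated)
Conditions: POCl3, DMF, 0 °C to 70 °C; then aq NaOAc
Reagents that add atoms: N,N-dimethylformamide, CN(C)C=O; water, O
Why: Vilsmeier–Haack formylation at C5 of 4, the only unhindered position that is ortho to OMe and para to a benzyloxy group (C3 lies between two alkoxy groups), as in the formylation of 1,2,4-trimethoxybenzene.

Step 4
Reactants: 7 4-methoxybenzaldehyde; 8 diethyl succinate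
Product: 10 (E)-3-(ethoxycarbonyl)-4-(4-methoxyphenyl)but-3-enoic acid, via paraconic lactone 9 (not isolated)
Conditions: KOtBu, tBuOH, reflux; then aq HCl
Reagents that add atoms: none
Why: Stobbe condensation, in which the succinate enolate adds to the aldehyde, the aldolate lactonises onto the distal ester to give 9, and irreversible eliminative ring opening gives the half-ester with the aryl group trans to the ester.

Step 5
Reactants: 10 (E)-3-(ethoxycarbonyl)-4-(4-methoxyphenyl)but-3-enoic acid
Product: 11 diethyl (E)-2-(4-methoxybenzylidene)succinate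
Conditions: EtOH, H2SO4 (cat.), reflux
Reagents that add atoms: ethanol, CCO
Why: Fischer esterification of the unhindered aliphatic acid, which restores the diester needed for a second enolisation at the CH2 group.

Step 6
Reactants: 11 diethyl (E)-2-(4-methoxybenzylidene)succinate; 6 4,5-bis(benzyloxy)-2-methoxybenzaldehyde
Product: 14 (2E,3E)-2-[4,5-bis(benzyloxy)-2-methoxybenzylidene]-3-(4-methoxybenzylidene)succinic acid, via arylidene lactone 12 (not isolated), via half-ester 13 (not isolated)
Conditions: KOtBu, tBuOH/toluene, reflux; then KOH, EtOH/H2O, reflux; then aq HCl, 0 °C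
Reagents that add atoms: potassium hydroxide, [K+].[OH-]
Why: second Stobbe condensation at the remaining CH2 group (aldol addition, lactonisation to 12, eliminative opening to 13) followed by saponification of the surviving ester, the standard way to bis(arylidene)succinic (fulgenic) acids, each aryl group ending trans to its carboxyl group.

Step 7
Reactants: 14 (2E,3E)-2-[4,5-bis(benzyloxy)-2-methoxybenzylidene]-3-(4-methoxybenzylidene)succinic acid
Product: 18 N,N'-[(1E,3E)-1-(4,5-bis(benzyloxy)-2-methoxyphenyl)-4-(4-methoxyphenyl)buta-1,3-diene-2,3-diyl]diformamide, via diacyl azide 15 (not isolated), via diisocyanate 16 (not isolated), via mixed anhydride 17 (not isolated)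
Conditions: DPPA (2.2 equiv), Et3N, toluene, 0 °C to rt; then 85 °C; then HCO2H (excess), rt
Reagents that add atoms: diphenylphosphoryl azide, [N-]=[N+]=NP(=O)(Oc1ccccc1)Oc1ccccc1; formic acid, OC=O
Why: double Curtius rearrangement, in which each vinyl carbon migrates to nitrogen with retention of the alkene geometry (any cyclic anhydride formed on activation is reopened by azide and reactivated by the second equivalent of DPPA), and each isocyanate then adds formic acid to a carbamic formic anhydride that loses CO2 to leave the formamide.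

Step 8
Reactants: 18 N,N'-[(1E,3E)-1-(4,5-bis(benzyloxy)-2-methoxyphenyl)-4-(4-methoxyphenyl)buta-1,3-diene-2,3-diyl]diformamide
Product: 20 N,N'-[6,7-bis(benzyloxy)-1-(4-methoxyphenyl)naphthalene-2,3-diyl]diformamide (O,O-dibenzyl melanocin E), via dihydronaphthalene 19 (not isolated)
Conditions: hν (365 nm), TFA (0.1 equiv), degassed anhydrous MeCN (2 mM), Ar, 20 °C
Reagents that add atoms: none
Why: Excitation of the diaryldiene chromophore equilibrates both C=C geometries and populates the s-cis rotamer, so that the arene bond C8a=C4a, C4=C3 and C2=C1 (naphthalene numbering) form a hexatriene that closes conrotatory in the excited state, a 6π electrocyclization that makes C1–C8a and thereby ring B, as in the photocyclization of aryl fulgides and 1,4-diarylbutadienes to 1-aryl-1,8a-dihydronaphthalenes. Intermediate 19 carries OMe on C8a next to H on C1 (anisyl and OMe trans from closure of the drawn isomer, which is irrelevant because both centres become sp2), and protonation of the methoxy group gives a cation delocalised onto the C7 benzyloxy oxygen and the C2 nitrogen, which loses the C1 proton, so ring B aromatises without any oxidant; this is the eliminative variant of the Mallory reaction known for ortho-methoxystilbenes. No stereocentre remains in the product. The step needs site selectivity among three closures (onto the methoxy-bearing carbon, onto the unsubstituted ortho carbon of the same ring, or through the anisyl ring onto the other diene terminus), and only the first has a leaving group, so under argon the other two dihydronaphthalenes cannot be dehydrogenated and reopen to the diene, which should funnel material into 20. Irradiation at 365 nm, where the naphthalene product and the isolated enamide units absorb weakly, together with sub-stoichiometric acid at ambient temperature, should protect the formamides from photochemical acyl shift, hydrolysis and ring closure to a naphthimidazole.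

Step 9
Reactants: 20 N,N'-[6,7-bis(benzyloxy)-1-(4-methoxyphenyl)naphthalene-2,3-diyl]diformamide
Product: 21 melanocin E
Conditions: H2 (1 atm), 10% Pd/C, EtOAc/MeOH, rt
Reagents that add atoms: none
Why: catalytic hydrogenolysis of the two aryl benzyl ethers under neutral conditions, which should leave the aryl methyl ether, the formamides and the naphthalene untouched (the catechol is worked up under argon).

**Compound list**

1 | 3,4-bis(benzyloxy)benzaldehyde | O=Cc1ccc(OCc2ccccc2)c(OCc2ccccc2)c1 | starting material
2 | 3,4-bis(benzyloxy)phenyl formate | O=COc1ccc(OCc2ccccc2)c(OCc2ccccc2)c1 | intermediate (not isolated)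
3 | 3,4-bis(benzyloxy)phenol | Oc1ccc(OCc2ccccc2)c(OCc2ccccc2)c1 | intermediate
4 | 1,2-bis(benzyloxy)-4-methoxybenzene | COc1ccc(OCc2ccccc2)c(OCc2ccccc2)c1 | intermediate
5 | N-[4,5-bis(benzyloxy)-2-methoxybenzylidene]-N-methylmethanaminium chloride | COc1cc(OCc2ccccc2)c(OCc2ccccc2)cc1C=[N+](C)C.[Cl-] | intermediate (not isolated)
6 | 4,5-bis(benzyloxy)-2-methoxybenzaldehyde | COc1cc(OCc2ccccc2)c(OCc2ccccc2)cc1C=O | intermediate
7 | 4-methoxybenzaldehyde | COc1ccc(C=O)cc1 | starting material
8 | diethyl succinate | CCOC(=O)CCC(=O)OCC | starting material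
9 | ethyl 2-(4-methoxyphenyl)-5-oxotetrahydrofuran-3-carboxylate (paraconic lactone, mixture of diastereomers) | CCOC(=O)C1CC(=O)OC1c1ccc(OC)cc1 | intermediate (not isolated)
10 | (E)-3-(ethoxycarbonyl)-4-(4-methoxyphenyl)but-3-enoic acid | CCOC(=O)/C(CC(=O)O)=C/c1ccc(OC)cc1 | intermediate
11 | diethyl (E)-2-(4-methoxybenzylidene)succinate | CCOC(=O)C/C(C(=O)OCC)=C\c1ccc(OC)cc1 | intermediate
12 | ethyl (4E)-2-[4,5-bis(benzyloxy)-2-methoxyphenyl]-4-(4-methoxybenzylidene)-5-oxotetrahydrofuran-3-carboxylate (mixture of diastereomers) | CCOC(=O)C1C(c2cc(OCc3ccccc3)c(OCc3ccccc3)cc2OC)OC(=O)/C1=C/c1ccc(OC)cc1 | intermediate (not isolated)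
13 | (2E,3E)-4-[4,5-bis(benzyloxy)-2-methoxyphenyl]-3-(ethoxycarbonyl)-2-(4-methoxybenzylidene)but-3-enoic acid | CCOC(=O)/C(=C/c1cc(OCc2ccccc2)c(OCc2ccccc2)cc1OC)C(\C(=O)O)=C/c1ccc(OC)cc1 | intermediate (not isolated)
14 | (2E,3E)-2-[4,5-bis(benzyloxy)-2-methoxybenzylidene]-3-(4-methoxybenzylidene)succinic acid | OC(=O)/C(=C/c1cc(OCc2ccccc2)c(OCc2ccccc2)cc1OC)C(\C(=O)O)=C/c1ccc(OC)cc1 | intermediate
15 | (2E,3E)-2-[4,5-bis(benzyloxy)-2-methoxybenzylidene]-3-(4-methoxybenzylidene)succinoyl diazide | [N-]=[N+]=NC(=O)/C(=C/c1cc(OCc2ccccc2)c(OCc2ccccc2)cc1OC)C(\C(=O)N=[N+]=[N-])=C/c1ccc(OC)cc1 | intermediate (not isolated)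
16 | (1E,3E)-1-[4,5-bis(benzyloxy)-2-methoxyphenyl]-2,3-diisocyanato-4-(4-methoxyphenyl)buta-1,3-diene | O=C=N/C(=C/c1cc(OCc2ccccc2)c(OCc2ccccc2)cc1OC)C(\N=C=O)=C/c1ccc(OC)cc1 | intermediate (not isolated)
17 | bis(carbamic formic anhydride) of the (1E,3E)-2,3-diaminodiene, each nitrogen carrying C(=O)OCHO | O=COC(=O)N/C(=C/c1cc(OCc2ccccc2)c(OCc2ccccc2)cc1OC)C(\NC(=O)OC=O)=C/c1ccc(OC)cc1 | intermediate (not isolated)
18 | N,N'-[(1E,3E)-1-(4,5-bis(benzyloxy)-2-methoxyphenyl)-4-(4-methoxyphenyl)buta-1,3-diene-2,3-diyl]diformamide (each aryl group trans to nitrogen, cis to the other half of the diene) | COc1cc(OCc2ccccc2)c(OCc2ccccc2)cc1/C=C(/NC=O)C(\NC=O)=C/c1ccc(OC)cc1 | intermediate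
19 | N,N'-[6,7-bis(benzyloxy)-8a-methoxy-1-(4-methoxyphenyl)-1,8a-dihydronaphthalene-2,3-diyl]diformamide (racemic, one enantiomer drawn; 1-anisyl and 8a-OMe trans; the C1 epimer from the photoisomerised diene leads to the same product) | COc1ccc(cc1)[C@@H]1C(NC=O)=C(NC=O)C=C2C=C(OCc3ccccc3)C(OCc3ccccc3)=C[C@]12OC | intermediate (not isolated)
20 | N,N'-[6,7-bis(benzyloxy)-1-(4-methoxyphenyl)naphthalene-2,3-diyl]diformamide (O,O-dibenzyl melanocin E) | COc1ccc(cc1)-c1c(NC=O)c(NC=O)cc2cc(OCc3ccccc3)c(OCc3ccccc3)cc12 | intermediate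
21 | melanocin E, N,N'-[6,7-dihydroxy-1-(4-methoxyphenyl)naphthalene-2,3-diyl]diformamide | COc1ccc(-c2c(NC=O)c(NC=O)cc3cc(O)c(O)cc23)cc1 | target

**Step count**

Total step count: 9.
Longest linear sequence: 7 steps (steps 1, 2, 3, 6, 7, 8, 9, from 1 to 21).

**Steps most likely to fail**

1. Step 8 (photochemical ring closure). The excited diene may close through the anisyl ring or onto the unsubstituted ortho carbon and then be drained by an irreversible thermal hydrogen shift to 1,2-dihydronaphthalenes. Alternatively the enamide units may degrade (acyl shift, hydrolysis) faster than methanol is lost. The fallback sets out from 14 and comes back to the route at 20; it closes ring B before any nitrogen is present.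
   - Acetic anhydride at rt should dehydrate 14 to the fulgide (3E,4E)-3-[4,5-bis(benzyloxy)-2-methoxybenzylidene]-4-(4-methoxybenzylidene)dihydrofuran-2,5-dione F1.
   - Irradiation of F1 at 365 nm in degassed toluene with a trace of TFA, the classical photocyclization of aryl fulgides, should form the same C1–C8a bond. It passes through 6,7-bis(benzyloxy)-4a-methoxy-4-(4-methoxyphenyl)-4,4a-dihydronaphtho[2,3-c]furan-1,3-dione F2 (not isolated) and, after loss of methanol, gives 6,7-bis(benzyloxy)-4-(4-methoxyphenyl)naphtho[2,3-c]furan-1,3-dione F3.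
   - Aqueous NaOH in THF followed by acidification should open F3 to 6,7-bis(benzyloxy)-1-(4-methoxyphenyl)naphthalene-2,3-dicarboxylic acid F4.
   - F4 is then taken through the DPPA/Et3N, 85 °C, formic acid protocol of step 7. It passes through 6,7-bis(benzyloxy)-1-(4-methoxyphenyl)naphthalene-2,3-dicarbonyl diazide F5, 6,7-bis(benzyloxy)-2,3-diisocyanato-1-(4-methoxyphenyl)naphthalene F6 and the corresponding bis(carbamic formic anhydride) F7 to give 20.

2. Step 7 (double Curtius rearrangement and formic acid quench). The mono-activated acid may be diverted into the cyclic anhydride so that the second rearrangement stays incomplete. During the quench a formamide N–H may add to the neighbouring isocyanate (cyclic urea), or the vinyl isocyanates may oligomerise. The fallback sets out from 14 and comes back at 18; it captures both isocyanates as stable carbamates and transfers the formyl group afterwards.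
   - DPPA, Et3N, tBuOH/toluene at 85 °C should give, through 15 and 16, di-tert-butyl [(1E,3E)-1-(4,5-bis(benzyloxy)-2-methoxyphenyl)-4-(4-methoxyphenyl)buta-1,3-diene-2,3-diyl]dicarbamate F8.
   - Double N-deprotonation with LiN(SiMe3)2 in THF at −78 °C and acylation with acetic formic anhydride should give the bis(N-tert-butoxycarbonyl-N-formyl) diene F9.
   - TFA in CH2Cl2 at 0 °C should remove only the tert-butoxycarbonyl groups (as 2-methylpropene and CO2) and leave 18.

3. Step 6 (second Stobbe condensation). The stabilised enolate of 11 may add only slowly to the hindered, electron-rich aldehyde 6, so that self-condensation of 11 and scrambling of alkene geometry under prolonged alkoxide heating compete. The fallback sets out from 6 and 8 and comes back at 14; it reverses the order of the two condensations, so that the hindered aldehyde meets the unhindered succinate and the second condensation uses the more reactive 4-methoxybenzaldehyde.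
   - Stobbe condensation of 6 with 8 (KOtBu, tBuOH) should pass through ethyl 2-[4,5-bis(benzyloxy)-2-methoxyphenyl]-5-oxotetrahydrofuran-3-carboxylate F10 (not isolated) to (E)-4-[4,5-bis(benzyloxy)-2-methoxyphenyl]-3-(ethoxycarbonyl)but-3-enoic acid F11.
   - Fischer esterification should give diethyl (E)-2-[4,5-bis(benzyloxy)-2-methoxybenzylidene]succinate F12.
   - Stobbe condensation of F12 with 7 should pass through ethyl (4E)-4-[4,5-bis(benzyloxy)-2-methoxybenzylidene]-2-(4-methoxyphenyl)-5-oxotetrahydrofuran-3-carboxylate F13 (not isolated) to (2E,3E)-2-[4,5-bis(benzyloxy)-2-methoxybenzylidene]-3-(ethoxycarbonyl)-4-(4-methoxyphenyl)but-3-enoic acid F14.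
   - Saponification of F14 with KOH in aqueous ethanol and acidification should give 14.

**Further compounds**

F1 | step 8 | (3E,4E)-3-[4,5-bis(benzyloxy)-2-methoxybenzylidene]-4-(4-methoxybenzylidene)dihydrofuran-2,5-dione | O=C1OC(=O)/C(=C/c2ccc(OC)cc2)/C1=C\c1cc(OCc2ccccc2)c(OCc2ccccc2)cc1OC
F2 | step 8 | 6,7-bis(benzyloxy)-4a-methoxy-4-(4-methoxyphenyl)-4,4a-dihydronaphtho[2,3-c]furan-1,3-dione (racemic, one enantiomer drawn) | COc1ccc(cc1)[C@@H]1C2=C(C=C3C=C(OCc4ccccc4)C(OCc4ccccc4)=C[C@]13OC)C(=O)OC2=O
F3 | step 8 | 6,7-bis(benzyloxy)-4-(4-methoxyphenyl)naphtho[2,3-c]furan-1,3-dione | COc1ccc(cc1)-c1c2C(=O)OC(=O)c2cc2cc(OCc3ccccc3)c(OCc3ccccc3)cc12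
F4 | step 8 | 6,7-bis(benzyloxy)-1-(4-methoxyphenyl)naphthalene-2,3-dicarboxylic acid | COc1ccc(cc1)-c1c(C(=O)O)c(C(=O)O)cc2cc(OCc3ccccc3)c(OCc3ccccc3)cc12
F5 | step 8 | 6,7-bis(benzyloxy)-1-(4-methoxyphenyl)naphthalene-2,3-dicarbonyl diazide | COc1ccc(cc1)-c1c(C(=O)N=[N+]=[N-])c(C(=O)N=[N+]=[N-])cc2cc(OCc3ccccc3)c(OCc3ccccc3)cc12
F6 | step 8 | 6,7-bis(benzyloxy)-2,3-diisocyanato-1-(4-methoxyphenyl)naphthalene | COc1ccc(cc1)-c1c(N=C=O)c(N=C=O)cc2cc(OCc3ccccc3)c(OCc3ccccc3)cc12
F7 | step 8 | bis(carbamic formic anhydride) of 6,7-bis(benzyloxy)-1-(4-methoxyphenyl)naphthalene-2,3-diamine | COc1ccc(cc1)-c1c(NC(=O)OC=O)c(NC(=O)OC=O)cc2cc(OCc3ccccc3)c(OCc3ccccc3)cc12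
F8 | step 7 | di-tert-butyl [(1E,3E)-1-(4,5-bis(benzyloxy)-2-methoxyphenyl)-4-(4-methoxyphenyl)buta-1,3-diene-2,3-diyl]dicarbamate | CC(C)(C)OC(=O)N/C(=C/c1cc(OCc2ccccc2)c(OCc2ccccc2)cc1OC)C(\NC(=O)OC(C)(C)C)=C/c1ccc(OC)cc1
F9 | step 7 | di-tert-butyl [(1E,3E)-1-(4,5-bis(benzyloxy)-2-methoxyphenyl)-4-(4-methoxyphenyl)buta-1,3-diene-2,3-diyl]bis(formylcarbamate) | CC(C)(C)OC(=O)N(C=O)/C(=C/c1cc(OCc2ccccc2)c(OCc2ccccc2)cc1OC)C(\N(C=O)C(=O)OC(C)(C)C)=C/c1ccc(OC)cc1
F10 | step 6 | ethyl 2-[4,5-bis(benzyloxy)-2-methoxyphenyl]-5-oxotetrahydrofuran-3-carboxylate (mixture of diastereomers) | CCOC(=O)C1CC(=O)OC1c1cc(OCc2ccccc2)c(OCc2ccccc2)cc1OC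
F11 | step 6 | (E)-4-[4,5-bis(benzyloxy)-2-methoxyphenyl]-3-(ethoxycarbonyl)but-3-enoic acid | CCOC(=O)/C(CC(=O)O)=C/c1cc(OCc2ccccc2)c(OCc2ccccc2)cc1OC
F12 | step 6 | diethyl (E)-2-[4,5-bis(benzyloxy)-2-methoxybenzylidene]succinate | CCOC(=O)C/C(C(=O)OCC)=C\c1cc(OCc2ccccc2)c(OCc2ccccc2)cc1OC
F13 | step 6 | ethyl (4E)-4-[4,5-bis(benzyloxy)-2-methoxybenzylidene]-2-(4-methoxyphenyl)-5-oxotetrahydrofuran-3-carboxylate (mixture of diastereomers) | CCOC(=O)C1C(c2ccc(OC)cc2)OC(=O)/C1=C/c1cc(OCc2ccccc2)c(OCc2ccccc2)cc1OC
F14 | step 6 | (2E,3E)-2-[4,5-bis(benzyloxy)-2-methoxybenzylidene]-3-(ethoxycarbonyl)-4-(4-methoxyphenyl)but-3-enoic acid | OC(=O)/C(=C/c1cc(OCc2ccccc2)c(OCc2ccccc2)cc1OC)C(\C(=O)OCC)=C/c1ccc(OC)cc1
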